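**Plan**

- Cuts, in retrosynthetic order: the three MOM ethers; the C3'–C1'' bond of the geranyl chain (back to an aryl bromide); the C4 ketone (back to an alcohol); the C3–O and C4–O bonds together (back to a C3=C4 alkene); that alkene (metathesis); the O1–C2 bond (allylic etherification).
- Enabling feature: O3 and the carbonyl oxygen on C4 sit on neighbouring carbons of the pyranone ring C. Both can therefore be placed at once on the C3=C4 bond of a flav-3-ene that has no carbonyl group and no epimerisable centre beside one.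
- Forward: ring A vinylphenol 6 (from 2-methylresorcinol, the third oxygen entering by C–H borylation/oxidation para to the methyl group) and ring B carbonate 11 are joined at O1–C2. Ring C is closed by metathesis, dioxygenated, oxidised at C4, and the geranyl chain is attached at C3' before deprotection.
- Stereochemistry: C2 from ligand control in the iridium-catalysed etherification; C3 from osmylation anti to the C2 aryl group; the 2E alkene is carried in from geranyl bromide.

Key step: step 11

Assumption (sense of induction in step 9): with aryl-substituted allyl carbonates and oxygen nucleophiles the (Ra,Rc,Rc) ligand is taken to give (R)-ethers, so its (Sa,Sc,Sc) mirror image is specified for the (S)-ether 12; were the sense the reverse, the other ligand enantiomer would be used and nothing else changes.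

**Route**

Step 1
Reactants: 1 2-methylresorcinol
Product: 2 1,3-bis(methoxymethoxy)-2-methylbenzene
Conditions: NaH, MOMCl, DMF, 0 °C → rt
Reagents that add atoms: chloromethyl methyl ether, COCCl
Why: Williamson-type O-alkylation of both phenoxides (MOM acetal protection) gives ethers that withstand every later basic, organometallic and oxidative step.

Step 2
Reactants: 2 1,3-bis(methoxymethoxy)-2-methylbenzene
Product: 4 3,5-bis(methoxymethoxy)-4-methylphenol, via aryl pinacol boronate 3 (not isolated)
Conditions: [Ir(OMe)(cod)]2 (1.5 mol %), 4,4'-di-tert-butyl-2,2'-bipyridine (3 mol %), B2pin2 (1.0 equiv), THF, 80 °C; then aq. NaOH, 30% H2O2, 0 °C → rt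
Reagents that add atoms: bis(pinacolato)diboron, CC1(C)OB(OC1(C)C)B1OC(C)(C)C(C)(C)O1 (boryl group of 3); hydrogen peroxide, OO (phenol oxygen of 4)
Why: Sterically governed iridium-catalysed aromatic C–H borylation attacks the only C–H without an ortho substituent (para to the methyl group), and oxidation of the C–B bond (aryl shift to peroxide oxygen) then reveals exactly the one free phenol that becomes O1, so no selective protection of a phloroglucinol is needed.

Step 3
Reactants: 4 3,5-bis(methoxymethoxy)-4-methylphenol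
Product: 5 6-hydroxy-2,4-bis(methoxymethoxy)-3-methylbenzaldehyde
Conditions: MgCl2 (anhydrous), Et3N, (CH2O)n, MeCN, 80 °C
Reagents that add atoms: paraformaldehyde (as formaldehyde), C=O
Why: Magnesium-phenoxide-mediated ortho-formylation (Casnati–Skattebøl) delivers formaldehyde within a chelate to the carbon beside the phenol oxygen; the two ortho carbons are equivalent, the para carbon carries the methyl group, and the basic medium spares the MOM acetals.

Step 4
Reactants: 5 6-hydroxy-2,4-bis(methoxymethoxy)-3-methylbenzaldehyde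
Product: 6 2-ethenyl-3,5-bis(methoxymethoxy)-4-methylphenol
Conditions: Ph3PCH3Br (2.5 equiv), KOtBu (2.4 equiv), THF, 0 °C → rt; used without storage
Reagents that add atoms: methyltriphenylphosphonium bromide, C[P+](c1ccccc1)(c1ccccc1)c1ccccc1.[Br-]
Why: Wittig methylenation with excess non-stabilised ylide, the first equivalent of base only forming the phenoxide, converts salicylaldehydes into 2-vinylphenols without protection.

Step 5
Reactants: 7 3-bromo-4-hydroxybenzaldehyde
Product: 8 3-bromo-4-(methoxymethoxy)benzaldehyde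
Conditions: MOMCl, i-Pr2NEt, CH2Cl2, 0 °C → rt
Reagents that add atoms: chloromethyl methyl ether, COCCl
Why: O-alkylation of the acidic para-formyl phenol (MOM protection) proceeds under mild amine base.

Step 6
Reactants: 8 3-bromo-4-(methoxymethoxy)benzaldehyde
Product: 9 ethyl (2E)-3-[3-bromo-4-(methoxymethoxy)phenyl]prop-2-enoate
Conditions: (EtO)2P(O)CH2CO2Et, NaH, THF, 0 °C → rt
Reagents that add atoms: triethyl phosphonoacetate, CCOC(=O)CP(=O)(OCC)OCC
Why: Horner–Wadsworth–Emmons olefination with a stabilised phosphonate anion gives the E-alkene under thermodynamic control.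

Step 7
Reactants: 9 ethyl (2E)-3-[3-bromo-4-(methoxymethoxy)phenyl]prop-2-enoate
Product: 10 (2E)-3-[3-bromo-4-(methoxymethoxy)phenyl]prop-2-en-1-ol
Conditions: i-Bu2AlH (2.2 equiv), CH2Cl2, −78 °C; aq. potassium sodium tartrate
Reagents that add atoms: none
Why: 1,2-Reduction of the unsaturated ester by the aluminium hydride at low temperature gives the allylic alcohol and leaves the alkene geometry and the aryl bromide untouched.

Step 8
Reactants: 10 (2E)-3-[3-bromo-4-(methoxymethoxy)phenyl]prop-2-en-1-ol
Product: 11 (2E)-3-[3-bromo-4-(methoxymethoxy)phenyl]prop-2-en-1-yl methyl carbonate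
Conditions: ClCO2Me, pyridine, CH2Cl2, 0 °C
Reagents that add atoms: methyl chloroformate, COC(=O)Cl
Why: Acylation of the primary allylic alcohol gives the linear methyl carbonate, the usual leaving group for iridium allyl chemistry.

Step 9
Reactants: 6 2-ethenyl-3,5-bis(methoxymethoxy)-4-methylphenol; 11 (2E)-3-[3-bromo-4-(methoxymethoxy)phenyl]prop-2-en-1-yl methyl carbonate
Product: 12 1-{[(1S)-1-[3-bromo-4-(methoxymethoxy)phenyl]prop-2-en-1-yl]oxy}-2-ethenyl-3,5-bis(methoxymethoxy)-4-methylbenzene
Conditions: [Ir(cod)Cl]2 (2 mol %), (Sa,Sc,Sc)-O,O'-(1,1'-binaphthyl-2,2'-diyl) N,N-bis(1-phenylethyl)phosphoramidite (4 mol %), preactivated with n-PrNH2; K3PO4, THF, rt → 40 °C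
Reagents that add atoms: none
Why: Iridium-catalysed asymmetric allylic etherification, in which the cyclometalated iridium phosphoramidite ionises the linear carbonate to an allyl complex and the phenoxide attacks its aryl-substituted terminus, gives the branched ether and sets C2 by ligand control; 2-vinylphenols are established nucleophiles for this reaction.

Step 10
Reactants: 12 1-{[(1S)-1-[3-bromo-4-(methoxymethoxy)phenyl]prop-2-en-1-yl]oxy}-2-ethenyl-3,5-bis(methoxymethoxy)-4-methylbenzene
Product: 13 (2S)-2-[3-bromo-4-(methoxymethoxy)phenyl]-5,7-bis(methoxymethoxy)-6-methyl-2H-chromene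
Conditions: second-generation Grubbs catalyst RuCl2(=CHPh)(PCy3)(H2IMes) (5 mol %), CH2Cl2 (0.01 M), 40 °C
Reagents that add atoms: none
Why: Ring-closing olefin metathesis, in which the ruthenium carbene loads on the monosubstituted allyl alkene and closes the six-membered ring onto the styrene with loss of ethylene, leaves the C2 stereocentre uninvolved.

Step 11
Reactants: 13 (2S)-2-[3-bromo-4-(methoxymethoxy)phenyl]-5,7-bis(methoxymethoxy)-6-methyl-2H-chromene
Product: 14 (2R,3S,4S)-2-[3-bromo-4-(methoxymethoxy)phenyl]-5,7-bis(methoxymethoxy)-6-methyl-3,4-dihydro-2H-chromene-3,4-diol (2,3-trans-3,4-cis)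
Conditions: OsO4 (2 mol %), NMO (1.5 equiv), acetone/H2O 10:1, 0 °C → rt; aq. Na2SO3
Reagents that add atoms: osmium tetroxide, O=[Os](=O)(=O)=O (delivers both oxygens); N-methylmorpholine N-oxide, C[N+]1([O-])CCOCC1 (restores the oxygen on osmium); water, O (hydrolysis of the osmate ester)
Why: OsO4 adds to C3=C4 in a concerted suprafacial [3+2] cycloaddition to give a cyclic glycolate of hexavalent osmium, which NMO re-oxidises and water hydrolyses, so both C–O bonds form on the same face. The closest known reaction type is the substrate-directed syn-dihydroxylation of flav-3-enes and other 2-substituted 2H-chromenes, which gives 2,3-trans-3,4-cis flavan-3,4-diols. No ring of the product is closed; the five-membered osmate ring is transient. C3 is controlled by the C2 stereocentre, because in the half-chair of the pyran ring the C2 aryl group blocks its own face and the oxidant arrives from the other side, placing O3 trans to the aryl group; C4 follows from the suprafacial addition (cis to O3) and is removed in step 12. The step needs diastereoface selectivity, secured by the C2 aryl group, and reaction at a single alkene, secured by the bromine that holds the place of the geranyl chain at C3'; the carbonyl-free substrate has no enolisable centre that the mildly basic medium could epimerise. The C2 descriptor changes from S to R only because the oxygenated C3 gains priority.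

Step 12
Reactants: 14 (2R,3S,4S)-2-[3-bromo-4-(methoxymethoxy)phenyl]-5,7-bis(methoxymethoxy)-6-methyl-3,4-dihydro-2H-chromene-3,4-diol
Product: 15 (2R,3R)-2-[3-bromo-4-(methoxymethoxy)phenyl]-3-hydroxy-5,7-bis(methoxymethoxy)-6-methyl-2,3-dihydro-4H-chromen-4-one
Conditions: DDQ (1.2 equiv), 1,4-dioxane, rt
Reagents that add atoms: none
Why: Chemoselective benzylic alcohol oxidation by hydride abstraction, in which DDQ takes the C4–H that is activated by the ortho and para oxygen donors of ring A and leaves the non-benzylic C3 alcohol alone, erases the C4 stereocentre and keeps C3 (now R by descriptor only).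

Step 13
Reactants: 16 geranyl bromide
Product: 17 tributyl[(2E)-3,7-dimethylocta-2,6-dien-1-yl]stannane
Conditions: Bu3SnH, LiN(i-Pr)2, THF, 0 °C; then 16, −78 °C → rt
Reagents that add atoms: tributyltin hydride, CCCC[SnH](CCCC)CCCC
Why: SN2 displacement of the primary allylic bromide by the stannyl anion gives the allylstannane with the E-alkene unchanged.

Step 14
Reactants: 15 (2R,3R)-2-[3-bromo-4-(methoxymethoxy)phenyl]-3-hydroxy-5,7-bis(methoxymethoxy)-6-methyl-2,3-dihydro-4H-chromen-4-one; 17 tributyl[(2E)-3,7-dimethylocta-2,6-dien-1-yl]stannane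
Product: 18 (2R,3R)-2-{3-[(2E)-3,7-dimethylocta-2,6-dien-1-yl]-4-(methoxymethoxy)phenyl}-3-hydroxy-5,7-bis(methoxymethoxy)-6-methyl-2,3-dihydro-4H-chromen-4-one
Conditions: Pd(PPh3)4 (5 mol %), DMF, 90 °C, argon
Reagents that add atoms: none
Why: Stille coupling (oxidative addition of zerovalent palladium to the aryl bromide, allyl transfer from tin, reductive elimination at the less hindered allyl terminus) forms the C3'–C1'' bond under neutral conditions that the base-sensitive ketol tolerates, and the chain enters only now because its two alkenes would have competed in step 11.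

Step 15
Reactants: 18 (2R,3R)-2-{3-[(2E)-3,7-dimethylocta-2,6-dien-1-yl]-4-(methoxymethoxy)phenyl}-3-hydroxy-5,7-bis(methoxymethoxy)-6-methyl-2,3-dihydro-4H-chromen-4-one
Product: 19 (2R,3R)-2-{3-[(2E)-3,7-dimethylocta-2,6-dien-1-yl]-4-hydroxyphenyl}-3,5,7-trihydroxy-6-methyl-2,3-dihydro-4H-chromen-4-one
Conditions: 3 M aq. HCl, MeOH, rt (to 40 °C if needed)
Reagents that add atoms: none
Why: Acid-catalysed acetal cleavage (transacetalisation to dimethoxymethane) should remove all three aryl MOM ethers, dilute acid near ambient temperature being chosen so that the geranyl alkenes are neither hydrated nor cyclised onto the 4'-phenol and the trans ketol, the more stable diastereomer, is not epimerised.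

**Compound list**

1 | 2-methylresorcinol (2-methylbenzene-1,3-diol) | Cc1c(O)cccc1O | starting material
2 | 1,3-bis(methoxymethoxy)-2-methylbenzene | Cc1c(OCOC)cccc1OCOC | intermediate
3 | 2-[3,5-bis(methoxymethoxy)-4-methylphenyl]-4,4,5,5-tetramethyl-1,3,2-dioxaborolane | Cc1c(OCOC)cc(B2OC(C)(C)C(C)(C)O2)cc1OCOC | intermediate
4 | 3,5-bis(methoxymethoxy)-4-methylphenol | Cc1c(OCOC)cc(O)cc1OCOC | intermediate
5 | 6-hydroxy-2,4-bis(methoxymethoxy)-3-methylbenzaldehyde | O=Cc1c(O)cc(OCOC)c(C)c1OCOC | intermediate
6 | 2-ethenyl-3,5-bis(methoxymethoxy)-4-methylphenol | C=Cc1c(O)cc(OCOC)c(C)c1OCOC | intermediate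
7 | 3-bromo-4-hydroxybenzaldehyde | O=Cc1ccc(O)c(Br)c1 | starting material
8 | 3-bromo-4-(methoxymethoxy)benzaldehyde | O=Cc1ccc(OCOC)c(Br)c1 | intermediate
9 | ethyl (2E)-3-[3-bromo-4-(methoxymethoxy)phenyl]prop-2-enoate | CCOC(=O)/C=C/c1ccc(OCOC)c(Br)c1 | intermediate
10 | (2E)-3-[3-bromo-4-(methoxymethoxy)phenyl]prop-2-en-1-ol | OC/C=C/c1ccc(OCOC)c(Br)c1 | intermediate
11 | (2E)-3-[3-bromo-4-(methoxymethoxy)phenyl]prop-2-en-1-yl methyl carbonate | COC(=O)OC/C=C/c1ccc(OCOC)c(Br)c1 | intermediate
12 | 1-{[(1S)-1-[3-bromo-4-(methoxymethoxy)phenyl]prop-2-en-1-yl]oxy}-2-ethenyl-3,5-bis(methoxymethoxy)-4-methylbenzene | C=C[C@H](Oc1cc(OCOC)c(C)c(OCOC)c1C=C)c1ccc(OCOC)c(Br)c1 | intermediate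
13 | (2S)-2-[3-bromo-4-(methoxymethoxy)phenyl]-5,7-bis(methoxymethoxy)-6-methyl-2H-chromene | Brc1cc([C@H]2Oc3cc(OCOC)c(C)c(OCOC)c3C=C2)ccc1OCOC | intermediate
14 | (2R,3S,4S)-2-[3-bromo-4-(methoxymethoxy)phenyl]-5,7-bis(methoxymethoxy)-6-methyl-3,4-dihydro-2H-chromene-3,4-diol | Brc1cc([C@H]2Oc3cc(OCOC)c(C)c(OCOC)c3[C@H](O)[C@@H]2O)ccc1OCOC | intermediate
15 | (2R,3R)-2-[3-bromo-4-(methoxymethoxy)phenyl]-3-hydroxy-5,7-bis(methoxymethoxy)-6-methyl-2,3-dihydro-4H-chromen-4-one | Brc1cc([C@H]2Oc3cc(OCOC)c(C)c(OCOC)c3C(=O)[C@@H]2O)ccc1OCOC | intermediate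
16 | geranyl bromide, (2E)-1-bromo-3,7-dimethylocta-2,6-diene | CC(C)=CCC/C(C)=C/CBr | starting material
17 | tributyl[(2E)-3,7-dimethylocta-2,6-dien-1-yl]stannane | CC(C)=CCC/C(C)=C/C[Sn](CCCC)(CCCC)CCCC | intermediate
18 | (2R,3R)-2-{3-[(2E)-3,7-dimethylocta-2,6-dien-1-yl]-4-(methoxymethoxy)phenyl}-3-hydroxy-5,7-bis(methoxymethoxy)-6-methyl-2,3-dihydro-4H-chromen-4-one | CC(C)=CCC/C(C)=C/Cc1cc([C@H]2Oc3cc(OCOC)c(C)c(OCOC)c3C(=O)[C@@H]2O)ccc1OCOC | intermediate
19 | (2R,3R)-2-{3-[(2E)-3,7-dimethylocta-2,6-dien-1-yl]-4-hydroxyphenyl}-3,5,7-trihydroxy-6-methyl-2,3-dihydro-4H-chromen-4-one | CC(C)=CCC/C(C)=C/Cc1cc([C@H]2Oc3cc(O)c(C)c(O)c3C(=O)[C@@H]2O)ccc1O | target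

**Totals and risks**

Total step count: 15. Longest linear sequence: 10 steps (steps 1–4, 9–12, 14, 15; the ring B branch through steps 5–8 is equally long).

Steps most likely to fail:

1. Step 9. The electron-rich benzylic allylic ether may ionise again at iridium, eroding enantiopurity and branched selectivity; C-allylation of the electron-rich ring or oligomerisation of the vinylphenol may also compete. The fallback forms O1–C2 by SN2 inversion instead and sets out from aldehyde 8. Addition of vinylmagnesium bromide (THF, −78 °C) gives racemic 1-[3-bromo-4-(methoxymethoxy)phenyl]prop-2-en-1-ol F1. Sharpless kinetic resolution (Ti(OiPr)4, D-(−)-diisopropyl tartrate, t-BuOOH, 4 Å sieves, CH2Cl2, −20 °C) should leave (1R)-1-[3-bromo-4-(methoxymethoxy)phenyl]prop-2-en-1-ol F2, the (S)-enantiomer being consumed as the epoxy alcohol (R)-[3-bromo-4-(methoxymethoxy)phenyl][(2S)-oxiran-2-yl]methanol F3 and removed by chromatography. Mitsunobu reaction of F2 with phenol 6 (PPh3, diisopropyl azodicarboxylate, toluene, 0 °C) then inverts the carbinol centre and comes back to the route at 12.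

2. Step 12. Hydride abstraction may be slow because the C4–H of the pseudo-axial alcohol lies near the plane of ring A, and the acidic hydroquinone by-product may ionise the labile C4 alcohol. The fallback separates the two hydroxyls by protection and sets out from diol 14. Silylation at the equatorial O3 (TBSCl, imidazole, DMF, 0 °C; O4 is pseudo-axial and crowded by the peri 5-OMOM group) should give (2R,3S,4S)-2-[3-bromo-4-(methoxymethoxy)phenyl]-3-[(tert-butyldimethylsilyl)oxy]-5,7-bis(methoxymethoxy)-6-methyl-3,4-dihydro-2H-chromen-4-ol F4. Dess–Martin periodinane (NaHCO3, CH2Cl2, rt) oxidises the remaining C4 alcohol to (2R,3R)-2-[3-bromo-4-(methoxymethoxy)phenyl]-3-[(tert-butyldimethylsilyl)oxy]-5,7-bis(methoxymethoxy)-6-methyl-2,3-dihydro-4H-chromen-4-one F5. HF·pyridine (THF, 0 °C) removes the silyl group and comes back to the route at 15.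

3. Step 14. The allyl group may be transferred with transposition (bond formation at the tertiary terminus), the 2E geometry may scramble through the allylpalladium intermediate, or oxidative addition at the hindered, electron-rich bromide may be slow and give protodebromination. The fallback reverses the polarity of the coupling and sets out from ketol 15. Miyaura borylation (B2pin2, KOAc, PdCl2(dppf), 1,4-dioxane, 80 °C) gives (2R,3R)-3-hydroxy-5,7-bis(methoxymethoxy)-2-[4-(methoxymethoxy)-3-(4,4,5,5-tetramethyl-1,3,2-dioxaborolan-2-yl)phenyl]-6-methyl-2,3-dihydro-4H-chromen-4-one F6. Suzuki–Miyaura allyl–aryl coupling of F6 with geranyl bromide 16 (Pd(PPh3)4, KF, THF, 50 °C), in which the aryl group is delivered to the unsubstituted terminus of the E-configured allylpalladium, comes back to the route at 18; stannane 17 and step 13 are then not needed.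

**Further compounds**

F1 | step 9 | rac-1-[3-bromo-4-(methoxymethoxy)phenyl]prop-2-en-1-ol | C=CC(O)c1ccc(OCOC)c(Br)c1
F2 | step 9 | (1R)-1-[3-bromo-4-(methoxymethoxy)phenyl]prop-2-en-1-ol | C=C[C@@H](O)c1ccc(OCOC)c(Br)c1
F3 | step 9 | (R)-[3-bromo-4-(methoxymethoxy)phenyl][(2S)-oxiran-2-yl]methanol | O[C@H](c1ccc(OCOC)c(Br)c1)[C@@H]1CO1
F4 | step 12 | (2R,3S,4S)-2-[3-bromo-4-(methoxymethoxy)phenyl]-3-[(tert-butyldimethylsilyl)oxy]-5,7-bis(methoxymethoxy)-6-methyl-3,4-dihydro-2H-chromen-4-ol | Brc1cc([C@H]2Oc3cc(OCOC)c(C)c(OCOC)c3[C@H](O)[C@@H]2O[Si](C)(C)C(C)(C)C)ccc1OCOC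
F5 | step 12 | (2R,3R)-2-[3-bromo-4-(methoxymethoxy)phenyl]-3-[(tert-butyldimethylsilyl)oxy]-5,7-bis(methoxymethoxy)-6-methyl-2,3-dihydro-4H-chromen-4-one | Brc1cc([C@H]2Oc3cc(OCOC)c(C)c(OCOC)c3C(=O)[C@@H]2O[Si](C)(C)C(C)(C)C)ccc1OCOC
F6 | step 14 | (2R,3R)-3-hydroxy-5,7-bis(methoxymethoxy)-2-[4-(methoxymethoxy)-3-(4,4,5,5-tetramethyl-1,3,2-dioxaborolan-2-yl)phenyl]-6-methyl-2,3-dihydro-4H-chromen-4-one | CC1(C)OB(OC1(C)C)c1cc([C@H]2Oc3cc(OCOC)c(C)c(OCOC)c3C(=O)[C@@H]2O)ccc1OCOC
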